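**Analysis of the target**

Target 25 is the tetracyclic C20 gibberellin that carries the number 17 in the A series, a triacid with carboxyl groups at C7, C19 and C20. Ring A (C1–C5, C10) is a cyclohexane trans-fused to cyclopentane ring B (C5, C6, C8, C9, C10), which is cis-fused at C8–C9 to ring C (C8, C9, C11–C14); ring D (C8, C14, C13, C16, C15) completes a bicyclo[3.2.1]octane. There are seven stereocentres (C4, C5, C6, C8, C9, C10, C13); C4, C8 and C10 are quaternary and C13 is a bridgehead tertiary carbinol. The C19 and C20 carboxyl groups are cis and 1,3-diaxial on ring A, H5 lies on the opposite face, H5 and H6 are trans, and H9 lies on the same face of ring C as the C15–C16 bridge. Sensitive features are the tertiary allylic alcohol next to the C16 methylene (acid triggers Wagner–Meerwein rearrangement of rings C and D), the epimerisable C6, and the two neopentyl esters at C4 and C10, which resist saponification. The difficulty is the contiguous array C4–C5–C10–C9–C8 with three quaternary carbons inside a bridged skeleton. The strategy rests on one feature: quaternary C8 belongs to both ring B and ring D, and C16 carries the exocyclic methylene beside the C13 carbinol. A C6 alkenylpalladium can therefore close ring B on an exocyclic C8=C15 alkene, which leaves palladium on neopentyl C15, and this closes ring D on a C13 vinyl group and ends as the C16 methylene.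

**Retrosynthetic reasoning**

25 to 22. The three acids are unmasked last from trimethyl ester 24, because the free acids and the acid-labile ring C–ring D unit are best exposed only at the end. C5–H and C6–H are taken back to the tetrasubstituted C5=C6 enoate 22. No carbon–carbon bond is cut; C5 is then set by protonation anti to the two axial esters and C6 by equilibration, on a finished and rigid skeleton.

22 to 20. The bonds C6–C8 and C15–C16 are cut together. Both end at carbons attached to quaternary C8, so a single palladium centre can make the first bond, rest on C15 without a β-hydrogen, and make the second. Cutting elsewhere (for example C8–C9 or C13–C14) offers no such relay. The gain is two rings, the quaternary C8, the methylene and the carbinol in one operation. The forward reaction needs the (Z)-enol triflate 20 (oxygen on the C10 side), an exocyclic C8=C15 alkene and a C13 vinyl group on the face of H9.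

20 to 16. The enol triflate comes from α-keto ester 19, and this from diacid 18. The C6 oxygen is carried from the start as a γ-lactone with C19 (in 16); oxidation of the lactone C6–H then releases the C6 ketone and the C19 carboxyl together, so no separate hydroxylation and alcohol oxidation are needed.

16 to 12. The C13–C16 bond is cut to ketone 14. A free β,γ-unsaturated ketone would risk conjugation of the C8 methylene and offers poor facial control. The C20 acid of 12 is therefore tied to C8 as iodolactone 13: this removes the alkene for the time being and places an axial oxygen on C8 that steers the vinyl nucleophile to the equatorial side of C13. A reductive elimination later returns both the acid and the methylene (15 to 16).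

12 to 8 and 3. The C9–C10 bond joins a quaternary carbon to a tertiary one and is cut by a Claisen rearrangement: the C20–O–C15 allyl enol ether 10 places C9 and C10 at the ends of a six-atom array. The rearrangement delivers the C8 methylene directly and C20 as an aldehyde (11), one oxidation from acid 12. A polar disconnection here would need a secondary electrophile at C9 and a neopentyl nucleophile.

8 to 4. The C10=C20 enol ether 8 comes from ketone 7 by a one-carbon ylide. Ketone 7 is cut at C4–C18 and C5–C6: conjugate addition of a methyl nucleophile to enone ester 4 sets C4 by catalyst control, and the resulting enolate is trapped at C5 by a two-carbon aldehyde ester. Lactonisation onto the C19 ester fixes C5 relative to C4.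

3 to 1. Ring C alcohol 3 has the 1,3-relationship of C8 and C13 that a meta-disubstituted arene offers; dissolving-metal reduction of 1 and ketal exchange of enol ether 2 give it in two steps.

**Alternatives that were turned down**

Alternative 1: Ring C is cut at C8–C9 and C13–C14, with ring B closing through the C6–C5–C10 tether. The forward key step is a thermal intramolecular Diels–Alder reaction of a C9–C11–C12–C13 silyloxy diene with the C8=C14 bond of a 2-substituted enal unit, giving tricycle A1.
- For it: a pericyclic step is less capricious than a palladium cascade through a neopentyl intermediate, the B–C cis fusion follows from the tether, and C8 arrives with a C15 aldehyde. On reliability of the key step it is stronger than the chosen route.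
- Against it: the diene terminus C13 carries both the silyloxy and the alkynyl group, so one of them sits inside the s-cis diene and slows the cycloaddition, and the C13 configuration depends on a diene geometry that is hard to fix. The tether must already hold C4, C5, C6 and quaternary C10 in the right relative configuration, built on an open chain.
- Comparison: after A1, ring D still has to be closed (C15–C16), the C15 oxygen removed and the C11=C12 bond reduced. The chosen strategy closes ring D and sets the methylene and the carbinol in the key step, and needs only two steps afterwards.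

Alternative 2: The bonds C9–C11 and C1–C10 are cut. The forward key step is a tin-mediated radical cascade: a primary C11 radical adds 6-exo to C9 of a ring B enoate and the resulting C10 radical is allylated by an allylstannane, giving A2.
- For it: the bicyclo[3.2.1]octane is built early, radicals tolerate congestion well, and C9 and C10 are formed together. For making a hindered bond it is at least as good as the Claisen step used here.
- Against it: the tertiary α-ester radical at C10 must be trapped intermolecularly in competition with hydrogen abstraction, and the face of C10 is only weakly biased. The C4 quaternary centre has to be set on a side chain next to C5 under acyclic control.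
- Comparison: ring A is closed late by metathesis, followed by hydrogenation of C2=C3 and methylenation at C16. The chosen strategy sets C4 inside a ring by catalyst control and C10 through an ordered chair transition state, and it avoids stoichiometric tin.

Alternative 3: Ring B is cut at C5–C6 and traced to a six-membered ring B of a natural ent-kaurane diterpenoid. The forward key step is photolysis of a ring B α-diazoketone in an alcohol; Wolff rearrangement contracts the ring, the ketene is trapped as the C7 methyl ester, and the product is A3.
- For it: nearly all stereocentres come from the natural skeleton and the key step ends two operations from the target. On step count after the diazoketone and on stereochemical security it is clearly stronger.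
- Against it: it is a relay from a natural diterpenoid and not a synthesis from simple materials. C20 of such a skeleton is an unactivated angular methyl group that must be oxidised to a carboxyl group, and C6 and C7 must be oxygenated on an unactivated ring to reach the diazoketone.
- Comparison: the chosen strategy is de novo, carries C20 at the right oxidation level from the Claisen step, and leaves rings A and C open to variation.

Key step: step 14

Remark on the chemistry: gibberellin numbering (C1–C20) is used for all intermediates; centres that are destroyed later (C6 up to compound 17, C5 in 18 and 19, C10 and C20 in 9) are carried as epimer mixtures and are left undefined in the SMILES.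

Step 1
Reactants: 1 3-methoxybenzyl alcohol
Product: 2 (5-methoxycyclohexa-1,4-dien-1-yl)methanol
Conditions: Li, NH3 (l), THF, t-BuOH, −78 to −33 °C
Reagents that add atoms: none
Why: Birch reduction; the methoxy and alkyl groups end up on the two remaining double bonds, and the benzylic oxygen is protected from hydrogenolysis as its lithium alkoxide.

Step 2
Reactants: 2 (5-methoxycyclohexa-1,4-dien-1-yl)methanol
Product: 3 (1,4-dioxaspiro[4.5]dec-7-en-7-yl)methanol
Conditions: HOCH2CH2OH, PPTS (cat.), CH2Cl2, rt
Reagents that add atoms: ethylene glycol, OCCO
Why: Acid-catalysed acetal exchange of the enol ether gives the dioxolane; the C8=C9 alkene is β,γ to the masked C13 carbonyl and cannot move into conjugation with a ketal.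

Step 3
Reactants: 4 methyl 3-oxocyclohex-1-ene-1-carboxylate
Product: 7 methyl (3aS,7aR)-7a-methyl-1,4-dioxooctahydro-2-benzofuran-3-carboxylate (keto lactone; C6 epimers), via methylzinc enolate 5 (not isolated), via aldol adduct 6 (not isolated)
Conditions: Me2Zn, Cu(OTf)2 (cat.), chiral sulfonate-bearing imidazolinium salt (NHC precursor, cat.), Et2O, −30 °C; then OHC–CO2Me, −78 °C to rt; aq NH4Cl
Reagents that add atoms: dimethylzinc, C[Zn]C; methyl glyoxylate, COC(=O)C=O
Why: Copper-catalysed asymmetric conjugate addition sets quaternary C4 (ligand enantiomer chosen for the R configuration), and the zinc enolate adds to the glyoxylate at C5 (tandem conjugate addition–aldol). The aldolate should equilibrate by retro-aldol reaction, and only the adduct with C6 cis to the C19 ester can lactonise, so C5 is fixed relative to C4 in the cis-fused γ-lactone.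

Step 4
Reactants: 7 keto lactone
Product: 8 C10 methoxymethylidene derivative of 7 (methyl enol ether; E/Z mixture)
Conditions: MeOCH2PPh3Cl, KN(SiMe3)2, THF, 0 °C to rt
Reagents that add atoms: (methoxymethyl)triphenylphosphonium chloride, COC[P+](c1ccccc1)(c1ccccc1)c1ccccc1.[Cl-]
Why: Wittig methoxymethylenation brings in C20; the unstabilised ylide should add to the ketone faster than it removes the hindered C5–H, so the β-acyloxy ketone is not opened by elimination. The enol ether geometry is irrelevant because it equilibrates under the acid of the next step.

Step 5
Reactants: 8 methyl enol ether; 3 (1,4-dioxaspiro[4.5]dec-7-en-7-yl)methanol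
Product: 11 C20 aldehyde from the Claisen rearrangement, via mixed acetal 9 (not isolated), via allyl enol ether 10 (not isolated)
Conditions: EtCO2H (cat.), xylenes, 145 °C, MeOH distilled off
Reagents that add atoms: none
Why: Acid-catalysed exchange of the methyl enol ether gives allyl enol ether 10, which undergoes Claisen rearrangement through a chair transition state. The allyloxy group sits cis to the unbranched C1 arm, so the branched C5 arm is equatorial in the chair, and C9 is delivered to the convex face of the cis-fused lactone, opposite the axial C19 carbonyl and past the small axial H5. This sets C10 (C20 cis to C19) and C9 in the required relative configuration and forms the C8 methylene directly.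

Step 6
Reactants: 11 C20 aldehyde
Product: 12 C20 carboxylic acid
Conditions: NaClO2, NaH2PO4, 2-methyl-2-butene, t-BuOH/H2O, rt
Reagents that add atoms: sodium chlorite, [Na+].[O-]Cl=O
Why: Pinnick oxidation of the neopentyl aldehyde; the scavenger protects the 1,1-disubstituted alkene, and the buffered medium spares the dioxolane.

Step 7
Reactants: 12 C20 carboxylic acid
Product: 13 iodolactone (C20 to C8 γ-lactone; C15 iodide; C13 dioxolane)
Conditions: I2, NaHCO3, MeCN/H2O, 0 °C
Reagents that add atoms: iodine, II
Why: 5-exo iodolactonisation; the carboxylate on C10 opens the iodonium ion at tertiary C8 axially and on the face of C10 (cis-fused lactone). The alkene is thereby stored and an axial oxygen is placed on C8.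

Step 8
Reactants: 13 iodolactone
Product: 14 C13 ketone
Conditions: 1 M HCl, THF, rt
Reagents that add atoms: water, O
Why: Acetal hydrolysis; with C8 sp3 there is no alkene to conjugate, and both lactones are stable to dilute acid.

Step 9
Reactants: 14 C13 ketone
Product: 15 C13 vinyl carbinol (hydroxyl axial and cis to C10; vinyl equatorial and cis to C15 and H9)
Conditions: CH2=CHMgBr, CeCl3, THF, −78 °C; aq NH4Cl
Reagents that add atoms: vinylmagnesium bromide, C=C[Mg]Br
Why: Organocerium-mediated Grignard addition, which limits enolisation (and so β-elimination of the C8 acyloxy group) and spares the hindered lactones and the ester. The axial C8–O bond is syn-axial to the axial trajectory at C13, so the vinyl group enters equatorially, as with 3-axially substituted cyclohexanones.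

Step 10
Reactants: 15 C13 vinyl carbinol
Product: 16 C20 acid with the C8=C15 methylene restored
Conditions: Zn, AcOH, THF, rt
Reagents that add atoms: none
Why: Reductive elimination of the β-acyloxy iodide returns the exocyclic alkene and the C20 acid; the tertiary allylic alcohol tolerates acetic acid at room temperature.

Step 11
Reactants: 16 C20 acid
Product: 18 keto diacid, via hemiketal 17 (not isolated)
Conditions: KN(SiMe3)2 (3.3 equiv), THF, −78 °C; then 2-(phenylsulfonyl)-3-phenyloxaziridine; then cold 0.5 M HCl
Reagents that add atoms: 2-(phenylsulfonyl)-3-phenyloxaziridine, O=S(=O)(N1OC1c1ccccc1)c1ccccc1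
Why: Enolate hydroxylation with an N-sulfonyloxaziridine; C6–H (α to the C7 ester) is the only enolisable C–H after the carboxyl and hydroxyl groups are deprotonated. The α-acyloxy-α-hydroxy ester 17 collapses to the C6 ketone and releases the C19 carboxylate; after acidification 18 may rest in part as a lactol, which the base of step 12 opens again.

Step 12
Reactants: 18 keto diacid
Product: 19 keto triester
Conditions: MeI, KHCO3, DMF, rt
Reagents that add atoms: iodomethane, CI
Why: Carboxylate O-alkylation (SN2 at iodomethane) esterifies both neopentyl carboxyl groups, where acyl substitution would be too slow. Bicarbonate is too weak to enolise C5 or to ionise the tertiary alcohol, and no reagent is present that could add to the electrophilic C6 ketone.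

Step 13
Reactants: 19 keto triester
Product: 20 (Z)-enol triflate (triflate oxygen on the C10 side of C5=C6)
Conditions: KN(SiMe3)2 (2.1 equiv), THF, −78 °C; then PhNTf2; aq NH4Cl
Reagents that add atoms: N-phenylbis(trifluoromethanesulfonimide), O=S(=O)(N(c1ccccc1)S(=O)(=O)C(F)(F)F)C(F)(F)F
Why: Enolisation of the α-keto ester at C5 (its only α-hydrogen) and O-sulfonylation; the second equivalent of base holds the C13 hydroxyl as an unreactive tertiary alkoxide. By allylic 1,3-strain the larger CO2Me group of the enolate should lie next to the C4 methyl group and the oxygen next to the more crowded C10, which gives the geometry needed in step 14.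

Step 14
Reactants: 20 (Z)-enol triflate
Product: 22 5,6-didehydro trimethyl ester, via neopentylpalladium triflate 21 (not isolated)
Conditions: Pd(PPh3)4 (10 mol %), Et3N, MeCN, 80 °C
Reagents that add atoms: none
Why: Oxidative addition of zerovalent palladium into the C6–O bond gives a cationic divalent alkenylpalladium that is cis to C10 on the C5=C6 bond. Syn carbopalladation of the 1,1-disubstituted C8=C15 alkene is 5-exo-trig (bond C6–C8, ring B) and leaves palladium on C15 in 21, which has no β-hydrogen because C8 is now quaternary. This neopentylpalladium inserts 5-exo-trig at the internal carbon of the C13 vinyl group (bond C15–C16, ring D), and β-hydride elimination of the single C16–H from the C17–palladium species gives the C16 methylene; Et3N returns zerovalent palladium. The closest known reaction type is the intramolecular domino Heck cyclisation in which a neopentyl alkylpalladium formed at a new quaternary carbon closes a bicyclo[3.2.1]octane. The only new stereocentre, C8, is controlled by C9: the short C10–C9 tether lets C6 reach C8 only on the face of ring C that carries C10, so ring B is cis-fused and C15 is pushed to the face of H9. Ring D can close because the C13 vinyl group was placed on that same face in step 9 and becomes 1,3-diaxial to C15 once ring C flips. The step needs the second insertion to outrun 3-exo attack of the C15–palladium bond on C5=C6 and reduction of the alkylpalladium; the nearby monosubstituted vinyl group and the crowded, electron-poor tetrasubstituted enoate should secure this. Migration of the new methylene by palladium hydride should be limited by the non-coordinating triflate and the excess amine.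

Step 15
Reactants: 22 5,6-didehydro trimethyl ester
Product: 24 target trimethyl ester, via 6-epimer 23 (not isolated)
Conditions: Mg, MeOH, rt; then NaOMe, MeOH, 60 °C
Reagents that add atoms: none
Why: Dissolving-metal conjugate reduction of the enoate; C5 is protonated on the face anti to the two axial esters at C4 and C10 (H5 trans to C19 and C20). Methoxide then equilibrates C6 to the more stable epimer, with C7 anti to C4 (H5 and H6 trans); the isolated alkene and the tertiary alcohol are inert.

Step 16
Reactants: 24 target trimethyl ester
Product: 25 target triacid
Conditions: n-PrSLi, HMPA, 50 °C; then cold 1 M HCl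
Reagents that add atoms: none
Why: Nucleophilic demethylation (SN2 at the methyl groups) cleaves the neopentyl C19 and C20 esters, where acyl attack fails, without strong acid. The carboxylates formed are configurationally stable at C6, and the acid work-up is kept brief and cold to protect the ring C–ring D unit.

Compound list
1 | 3-methoxybenzyl alcohol | COc1cccc(CO)c1 | starting material
2 | (5-methoxycyclohexa-1,4-dien-1-yl)methanol | COC1=CCC=C(CO)C1 | intermediate
3 | (1,4-dioxaspiro[4.5]dec-7-en-7-yl)methanol (ring C alcohol: C15 hydroxymethyl on C8, C8=C9 alkene, C13 dioxolane) | OCC1=CCCC2(C1)OCCO2 | intermediate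
4 | methyl 3-oxocyclohex-1-ene-1-carboxylate | COC(=O)C1=CC(=O)CCC1 | starting material
5 | methylzinc enolate of methyl (R)-1-methyl-3-oxocyclohexane-1-carboxylate (C10–O–ZnMe, C5=C10) | COC(=O)[C@]1(C)CCCC(O[Zn]C)=C1 | intermediate (not isolated)
6 | methyl (1R)-2-(1-hydroxy-2-methoxy-2-oxoethyl)-1-methyl-3-oxocyclohexane-1-carboxylate (aldol adduct, present as its methylzinc alkoxide; C5 and C6 epimers) | COC(=O)[C@]1(C)CCCC(=O)C1C(O)C(=O)OC | intermediate (not isolated)
7 | methyl (3aS,7aR)-7a-methyl-1,4-dioxooctahydro-2-benzofuran-3-carboxylate (cis-fused C19 to C6 γ-lactone, C10 ketone; C6 epimers) | C[C@@]12CCCC(=O)[C@@H]1C(C(=O)OC)OC2=O | intermediate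
8 | C10 methoxymethylidene derivative of 7 (C10=C20H–OMe; E/Z mixture) | C[C@@]12CCCC(=COC)[C@@H]1C(C(=O)OC)OC2=O | intermediate
9 | mixed C20 acetal formed from 8 and 3 (C20 bears OMe and the C15 oxygen; C10–H) | C[C@@]12CCCC(C(OC)OCC3=CCCC4(C3)OCCO4)[C@@H]1C(C(=O)OC)OC2=O | intermediate (not isolated)
10 | allyl enol ether C10=C20H–O–C15H2–C8=C9 (oxygen cis to C1) | C[C@@]12CCC/C(=C\OCC3=CCCC4(C3)OCCO4)[C@@H]1C(C(=O)OC)OC2=O | intermediate (not isolated)
11 | C20 aldehyde: quaternary C10 bears CHO (cis to the C19 lactone carbonyl) and C9 of ring C (C8 exocyclic methylene, C13 dioxolane) | C[C@@]12CCC[C@@](C=O)([C@@H]3CCC4(CC3=C)OCCO4)[C@@H]1C(C(=O)OC)OC2=O | intermediate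
12 | C20 carboxylic acid corresponding to 11 | C[C@@]12CCC[C@@](C(=O)O)([C@@H]3CCC4(CC3=C)OCCO4)[C@@H]1C(C(=O)OC)OC2=O | intermediate
13 | iodolactone: C20 to C8 γ-lactone cis-fused to ring C, C15 iodide, C13 dioxolane | C[C@@]12CCC[C@]3(C(=O)O[C@@]4(CI)CC5(CC[C@@H]34)OCCO5)[C@@H]1C(C(=O)OC)OC2=O | intermediate
14 | C13 ketone of the iodolactone | C[C@@]12CCC[C@]3(C(=O)O[C@@]4(CI)CC(=O)CC[C@@H]34)[C@@H]1C(C(=O)OC)OC2=O | intermediate
15 | C13 vinyl carbinol of the iodolactone (OH cis to C10 and to the lactone oxygen; vinyl cis to C15) | C[C@@]12CCC[C@]3(C(=O)O[C@@]4(CI)C[C@](O)(C=C)CC[C@@H]34)[C@@H]1C(C(=O)OC)OC2=O | intermediate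
16 | C20 acid bearing the C8 exocyclic methylene and the C13 vinyl carbinol; C19 to C6 lactone intact | C[C@@]12CCC[C@@](C(=O)O)([C@@H]3CC[C@@](O)(C=C)CC3=C)[C@@H]1C(C(=O)OC)OC2=O | intermediate
17 | C6-hydroxylated lactone (hemiketal, formed as its potassium salt) | C[C@@]12CCC[C@@](C(=O)O)([C@@H]3CC[C@@](O)(C=C)CC3=C)[C@@H]1C(O)(C(=O)OC)OC2=O | intermediate (not isolated)
18 | keto diacid: C19,C20-diacid bearing a methyl oxalyl group on C5 (C6 ketone, C7 methyl ester; C5 epimers) | C[C@@]1(C(=O)O)CCC[C@@](C(=O)O)([C@@H]2CC[C@@](O)(C=C)CC2=C)C1C(=O)C(=O)OC | intermediate
19 | keto triester: C19,C20-dimethyl ester of 18 | C[C@@]1(C(=O)OC)CCC[C@@](C(=O)OC)([C@@H]2CC[C@@](O)(C=C)CC2=C)C1C(=O)C(=O)OC | intermediate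
20 | (Z)-enol triflate, ring A–ring C seco precursor (C5=C6, OTf on the C10 side, C8=C15 methylene, C13 vinyl carbinol) | C=C[C@]1(O)CC[C@H](C(=C)C1)[C@]1(C(=O)OC)CCC[C@@](C)(C(=O)OC)/C1=C(/OS(=O)(=O)C(F)(F)F)C(=O)OC | intermediate
21 | C15 neopentylpalladium triflate after ring B closure (phosphine ligands not shown) | C=C[C@]1(O)CC[C@@H]2[C@](C[Pd]OS(=O)(=O)C(F)(F)F)(C1)C(C(=O)OC)=C3[C@](C)(C(=O)OC)CCC[C@@]23C(=O)OC | intermediate (not isolated)
22 | 5,6-didehydro derivative of trimethyl ester 24 (tetracyclic C5=C6 enoate) | C=C1C[C@]23C[C@@]1(O)CC[C@H]2[C@]1(C(=O)OC)CCC[C@@](C)(C(=O)OC)C1=C3C(=O)OC | intermediate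
23 | 6-epimer of trimethyl ester 24 | C=C1C[C@]23C[C@@]1(O)CC[C@H]2[C@]1(C(=O)OC)CCC[C@@](C)(C(=O)OC)[C@H]1[C@H]3C(=O)OC | intermediate (not isolated)
24 | trimethyl ester of target 25 (C7, C19 and C20 methyl esters) | C=C1C[C@]23C[C@@]1(O)CC[C@H]2[C@]1(C(=O)OC)CCC[C@@](C)(C(=O)OC)[C@H]1[C@@H]3C(=O)OC | intermediate
25 | target gibberellin triacid (13-hydroxyl, C16 methylene, carboxyl groups at C7, C19 and C20; number 17 of the gibberellin A series) | C=C1C[C@]23C[C@@]1(O)CC[C@H]2[C@]1(C(=O)O)CCC[C@@](C)(C(=O)O)[C@H]1[C@@H]3C(=O)O | target

Total step count: 16. Longest linear sequence: 14 steps (steps 3–16 from 4; equally steps 1, 2 and 5–16 from 1).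

Steps least certain to work

Step 14 (key step). The cascade may stop after ring B: the C15 alkylpalladium can be reduced, can attack the C5=C6 bond 3-exo and rearrange to a ring-expanded skeleton, or can fail to reach the vinyl group if ring C does not flip. Oxidative addition at the crowded tetrasubstituted triflate may also be slow, and the product methylene may migrate into the ring through palladium hydride re-addition. The fallback replaces the alkene acceptor by an alkyne and ends the cascade by hydride capture instead of β-hydride loss. It sets out from ketone 14 and comes back at 22. Ethynylmagnesium bromide with CeCl3 would give the ethynyl carbinol F1 (same facial control as in step 9), Zn/AcOH the acid F2, the oxaziridine oxidation the keto diacid F3, MeI/KHCO3 the triester F4, and KN(SiMe3)2/PhNTf2 the ethynyl enol triflate F5. With Pd(PPh3)4 and HCO2Na in DMF the C15 alkylpalladium should insert the alkyne 5-exo-dig (faster than alkene insertion and with no β-hydride step to go wrong), and formate reduction of the C17 alkenylpalladium would give 22.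

Step 5. The exchange may stall at mixed acetal 9, the dioxolane may be lost to the hot acid, or a boat transition state or attack on the wrong face of C10 may erode control at C9 and C10. The fallback changes both the enol component and the way it is made; it sets out from 7 and comes back at 12, so it also bypasses the basic ylide of step 4, where opening of the β-acyloxy ketone by elimination is a risk. Kinetic enolisation at C1 and triflation would give the C10 enol triflate F6; carbonylation (Pd(OAc)2, PPh3, CO, BnOH, Et3N) the benzyl enoate F7; hydrogenation over Pd/C, with loss of the benzyl group, the saturated acid F8; and Steglich esterification with 3 the allylic ester F9. Ireland–Claisen rearrangement of F9 (excess LiN(i-Pr)2, Me3SiCl, THF–DMPU, −78 to 50 °C; the C6 ester is enolised as well and returns on work-up) would form the same C9–C10 bond below 60 °C and give acid 12 directly.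

Step 13. Enolisation may give the wrong enol geometry (oxygen on the C4 side), because the two flanks of C5 differ only moderately in size; that isomer cannot cyclise in step 14. The fallback fixes the geometry in a ring; it sets out from 15 and comes back at 20. Oxidation of 15 as in step 11, with the iodolactone kept, would give the keto acid F10 with only C19 free; MeI with KHCO3 would give its methyl ester F11; and Zn with NH4Cl in EtOH (chosen to spare the keto ester) would give the C20 acid F12. Enol lactonisation of this γ-keto acid (Ac2O, NaOAc) can only place the enol oxygen on the C10 side, giving the enol lactone F13. NaOMe in THF at −78 °C would open it at C20 to the C20 methyl ester and the geometrically defined enolate, which PhNTf2 would trap as 20.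

Step 3. The zinc enolate next to the new quaternary carbon may add slowly to the glyoxylate, the aldol adduct may dehydrate instead of lactonising, or the trans adduct may fail to equilibrate. The fallback separates the three events; it sets out from 4 and comes back at 7. The conjugate addition would be quenched with Me3SiCl to give the silyl enol ether F14; a Mukaiyama aldol addition to methyl glyoxylate (TiCl4, CH2Cl2, −78 °C) would give 6 as the free alcohol, and TsOH in toluene would epimerise C5 and close the lactone to 7.

Step 15. Electron transfer to the twisted, tetrasubstituted enoate may be too slow with magnesium, or transfer to the other esters may compete. The fallback reduces the carboxylate instead of the ester; it sets out from 22 and comes back at 24. Demethylation of 22 (n-PrSLi, HMPA) would give the 5,6-didehydro triacid F15; Li in NH3/THF reduces conjugated carboxylates cleanly and would give 25 together with its 6-epimer F16. Re-esterification of the mixture with MeI and KHCO3 in DMF and equilibration with NaOMe would return the material to 24.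

Further compounds
F1 | step 14 | C13 ethynyl carbinol of the iodolactone | C[C@@]12CCC[C@]3(C(=O)O[C@@]4(CI)C[C@](O)(C#C)CC[C@@H]34)[C@@H]1C(C(=O)OC)OC2=O
F2 | step 14 | C20 acid bearing the C8 methylene and the C13 ethynyl carbinol | C[C@@]12CCC[C@@](C(=O)O)([C@@H]3CC[C@@](O)(C#C)CC3=C)[C@@H]1C(C(=O)OC)OC2=O
F3 | step 14 | ethynyl analogue of keto diacid 18 | C[C@@]1(C(=O)O)CCC[C@@](C(=O)O)([C@@H]2CC[C@@](O)(C#C)CC2=C)C1C(=O)C(=O)OC
F4 | step 14 | ethynyl analogue of keto triester 19 | C[C@@]1(C(=O)OC)CCC[C@@](C(=O)OC)([C@@H]2CC[C@@](O)(C#C)CC2=C)C1C(=O)C(=O)OC
F5 | step 14 | ethynyl analogue of (Z)-enol triflate 20 | C#C[C@]1(O)CC[C@H](C(=C)C1)[C@]1(C(=O)OC)CCC[C@@](C)(C(=O)OC)/C1=C(/OS(=O)(=O)C(F)(F)F)C(=O)OC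
F6 | step 5 | C10 enol triflate of keto lactone 7 (C10=C1) | C[C@@]12CCC=C(OS(=O)(=O)C(F)(F)F)[C@@H]1C(C(=O)OC)OC2=O
F7 | step 5 | benzyl C20 enoate (C10=C1) | C[C@@]12CCC=C(C(=O)OCc3ccccc3)[C@@H]1C(C(=O)OC)OC2=O
F8 | step 5 | saturated C20 acid of the lactone (C10 epimers) | C[C@@]12CCCC(C(=O)O)[C@@H]1C(C(=O)OC)OC2=O
F9 | step 5 | C20 ester of F8 and ring C alcohol 3 | C[C@@]12CCCC(C(=O)OCC3=CCCC4(C3)OCCO4)[C@@H]1C(C(=O)OC)OC2=O
F10 | step 13 | iodolactone bearing the C19 acid and the C6 α-keto methyl ester | C[C@@]1(C(=O)O)CCC[C@]2(C(=O)O[C@@]3(CI)C[C@](O)(C=C)CC[C@@H]23)C1C(=O)C(=O)OC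
F11 | step 13 | C19 methyl ester of F10 | C[C@@]1(C(=O)OC)CCC[C@]2(C(=O)O[C@@]3(CI)C[C@](O)(C=C)CC[C@@H]23)C1C(=O)C(=O)OC
F12 | step 13 | C20 acid bearing the C19 methyl ester, the C6 α-keto ester and the C8 methylene | C[C@@]1(C(=O)OC)CCC[C@@](C(=O)O)([C@@H]2CC[C@@](O)(C=C)CC2=C)C1C(=O)C(=O)OC
F13 | step 13 | C20 to C6 enol lactone (C5=C6 inside the lactone) | C=C[C@]1(O)CC[C@H](C(=C)C1)[C@]12CCC[C@@](C)(C(=O)OC)C1=C(C(=O)OC)OC2=O
F14 | step 3 | trimethylsilyl enol ether of methyl (R)-1-methyl-3-oxocyclohexane-1-carboxylate | COC(=O)[C@]1(C)CCCC(O[Si](C)(C)C)=C1
F15 | step 15 | 5,6-didehydro triacid (tricarboxylic acid of 22) | C=C1C[C@]23C[C@@]1(O)CC[C@H]2[C@]1(C(=O)O)CCC[C@@](C)(C(=O)O)C1=C3C(=O)O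
F16 | step 15 | 6-epimer of target triacid 25 | C=C1C[C@]23C[C@@]1(O)CC[C@H]2[C@]1(C(=O)O)CCC[C@@](C)(C(=O)O)[C@H]1[C@H]3C(=O)O
A1 | alternative 1 | ring A–B–C tricycle bearing a C15 aldehyde on C8 and a silyloxy alkynyl C13 | O=C[C@]12C[C@](O[Si](C)(C)C(C)(C)C)(C#C[Si](C)(C)C)C=C[C@H]1[C@]1(C(=O)OC)CCC[C@@](C)(C(=O)OC)[C@H]1[C@@H]2C(=O)OC
A2 | alternative 2 | ring B–C–D tricycle bearing C10 allyl and C4 vinyl groups | O=C1C[C@]23C[C@@]1(O[Si](C)(C)C(C)(C)C)CC[C@H]2[C@@](CC=C)(C(=O)OC)[C@H]([C@@H]3C(=O)OC)[C@@](C)(C=C)C(=O)OC
A3 | alternative 3 | 13-acetate of the target trimethyl ester | C=C1C[C@]23C[C@@]1(OC(C)=O)CC[C@H]2[C@]1(C(=O)OC)CCC[C@@](C)(C(=O)OC)[C@H]1[C@@H]3C(=O)OC
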